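## Retrosynthetic overview

1. Target 10 ⇒ achiral stilbene bis-phenol 8: disconnect the benzylic C2–O bond of the dihydrofuran. This is the only ring formed, it is closed in the last step, and both stereocentres are set there by a chiral Brønsted acid via p-quinone methide 9.
2. 8 ⇒ alkenyl boronate 6 + 6-bromoeugenol 7 (Suzuki coupling, aryl–C3 bond).
3. 6 ⇒ propargyl ether 3 + B2pin2 + 4-iodo-2-methoxyphenol 4 (alkyne diboration, then terminal-selective Suzuki coupling, aryl–C2 bond).
4. 3 ⇒ eugenol 1 + propargyl bromide 2 (the CH2–OAr ether is carried from the start); 7 ⇒ eugenol 1 (ortho-bromination).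

Assumption: the sense of induction of the new step 5 cannot be predicted with confidence; the catalyst enantiomer that gives 10 is meant, and the first run (chiral HPLC/ECD) shows which one that is.

## Route

**Step 1**
Reactants: 1 eugenol (4-allyl-2-methoxyphenol); 2 propargyl bromide
Product: 3 4-allyl-2-methoxy-1-(prop-2-yn-1-yloxy)benzene
Conditions: K2CO3 (2 equiv), acetone, reflux
Reagents that add atoms: none
Why: Williamson ether synthesis (SN2 of potassium eugenolate on the propargylic bromide); no stereocentre.

**Step 2**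
Reactants: 3 4-allyl-2-methoxy-1-(prop-2-yn-1-yloxy)benzene; 4 4-iodo-2-methoxyphenol
Product: 6 4-[(E)-3-(4-allyl-2-methoxyphenoxy)-2-(4,4,5,5-tetramethyl-1,3,2-dioxaborolan-2-yl)prop-1-en-1-yl]-2-methoxyphenol (aryl and boron cis), via cis-1,2-bis(pinacolboryl)alkene 5 (not isolated)
Conditions: B2pin2 (1.05 equiv), Pt(PPh3)4 (3 mol%), DMF, 80 °C; then 4 (0.95 equiv), PdCl2(dppf) (3 mol%), 3 M aq K3PO4 (3 equiv), rt → 45 °C
Reagents that add atoms: bis(pinacolato)diboron, CC1(C)OB(OC1(C)C)B1OC(C)(C)C(C)(C)O1
Why: Pt(0)-catalysed syn-diboration of the terminal alkyne (allyl C=C and ethers are inert to Pt(PPh3)4/B2pin2) followed in the same flask by a Suzuki–Miyaura coupling that occurs selectively at the less hindered terminal C–B bond with retention, which fixes aryl on C-1 and boron on C-2; no stereocentre.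

**Step 3**
Reactants: 1 eugenol
Product: 7 4-allyl-2-bromo-6-methoxyphenol (6-bromoeugenol)
Conditions: NBS (1.0 equiv), i-Pr2NH (10 mol%), CH2Cl2, −20 → 0 °C, dark
Reagents that add atoms: N-bromosuccinimide, O=C1CCC(=O)N1Br
Why: amine-catalysed electrophilic aromatic bromination (SEAr) goes to the only free position ortho to the phenol OH much faster than NBS attacks the unactivated allyl C=C in dry CH2Cl2 at low temperature; no stereocentre.

**Step 4**
Reactants: 6 alkenyl pinacol boronate; 7 4-allyl-2-bromo-6-methoxyphenol
Product: 8 (E)-4-allyl-2-[3-(4-allyl-2-methoxyphenoxy)-1-(4-hydroxy-3-methoxyphenyl)prop-1-en-2-yl]-6-methoxyphenol (the two phenol rings cis on the alkene)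
Conditions: Pd(OAc)2 (3 mol%), SPhos (6 mol%), K3PO4 (3 equiv), THF/H2O 10:1, 40 °C, degassed
Reagents that add atoms: none
Why: Suzuki–Miyaura coupling of the internal alkenyl boronate with the unprotected o-bromophenol using a biarylphosphine catalyst that tolerates free phenols and hindered partners at 40 °C, mild enough to spare the allylic aryl ether and both allyl groups; no stereocentre, and the alkene geometry (retention) is irrelevant later.

**Step 5**
Reactants: 8 stilbene bis-phenol
Product: 10 (2S,3R)-5-allyl-3-[(4-allyl-2-methoxyphenoxy)methyl]-2-(4-hydroxy-3-methoxyphenyl)-7-methoxy-2,3-dihydrobenzofuran (the target), via p-quinone methide 9 (not isolated)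
Conditions: TRIP N-triflylphosphoramide (5 mol%, whichever enantiomer delivers 10), 4 Å MS, toluene (0.02 M), −20 °C
Reagents that add atoms: none
Why: Proposed new method: a confined chiral Brønsted acid, hydrogen-bonded through its basic P=O to the ortho-phenol OH, delivers its proton to one face of the alkene carbon bearing that ring (setting C3) and so unmasks the p-quinone methide/p-hydroxybenzyl cation 9 as a chiral contact ion pair, which the same phenol OH closes at once by 5-exo C–O bond formation anti to the CH2OAr group (setting C2, trans, the same closure that gives only trans-phenylcoumarans in biomimetic lignan couplings), the alkene geometry of 8 being erased in 9; the closest known reaction types are chiral-phosphoric-acid-catalysed oxa-1,6-additions to in situ generated p-quinone methides and chiral-acid-catalysed asymmetric intramolecular hydroalkoxylation of alkenes, but a tautomerisation–cyclisation of a 4-hydroxystilbene that sets two stereocentres has not been reported.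

## Compound list

1 | eugenol (4-allyl-2-methoxyphenol) | C=CCc1ccc(O)c(OC)c1 | starting material
2 | propargyl bromide (3-bromoprop-1-yne) | C#CCBr | starting material
3 | 4-allyl-2-methoxy-1-(prop-2-yn-1-yloxy)benzene | C=CCc1ccc(OCC#C)c(OC)c1 | intermediate
4 | 4-iodo-2-methoxyphenol | COc1cc(I)ccc1O | starting material
5 | 2,2'-[(E)-3-(4-allyl-2-methoxyphenoxy)prop-1-ene-1,2-diyl]bis(4,4,5,5-tetramethyl-1,3,2-dioxaborolane), boryl groups cis | C=CCc1ccc(OC/C(B2OC(C)(C)C(C)(C)O2)=C/B2OC(C)(C)C(C)(C)O2)c(OC)c1 | intermediate (not isolated)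
6 | 4-[(E)-3-(4-allyl-2-methoxyphenoxy)-2-(4,4,5,5-tetramethyl-1,3,2-dioxaborolan-2-yl)prop-1-en-1-yl]-2-methoxyphenol | C=CCc1ccc(OC/C(B2OC(C)(C)C(C)(C)O2)=C/c2ccc(O)c(OC)c2)c(OC)c1 | intermediate
7 | 4-allyl-2-bromo-6-methoxyphenol | C=CCc1cc(Br)c(O)c(OC)c1 | intermediate
8 | (E)-4-allyl-2-[3-(4-allyl-2-methoxyphenoxy)-1-(4-hydroxy-3-methoxyphenyl)prop-1-en-2-yl]-6-methoxyphenol | C=CCc1ccc(OC/C(c2cc(CC=C)cc(OC)c2O)=C/c2ccc(O)c(OC)c2)c(OC)c1 | intermediate
9 | (R)-4-[2-(5-allyl-2-hydroxy-3-methoxyphenyl)-3-(4-allyl-2-methoxyphenoxy)propylidene]-2-methoxycyclohexa-2,5-dien-1-one (catalyst-bound p-quinone methide) | C=CCc1ccc(OC[C@H](C=C2C=CC(=O)C(OC)=C2)c2cc(CC=C)cc(OC)c2O)c(OC)c1 | intermediate (not isolated)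
10 | (2S,3R)-5-allyl-3-[(4-allyl-2-methoxyphenoxy)methyl]-2-(4-hydroxy-3-methoxyphenyl)-7-methoxy-2,3-dihydrobenzofuran (2,3-trans) | C=CCc1ccc(OC[C@H]2c3cc(CC=C)cc(OC)c3O[C@@H]2c2ccc(O)c(OC)c2)c(OC)c1 | target

## Step count and risks

Total steps: 5. Longest linear sequence: 4 (steps 1, 2, 4, 5).

The step most likely to fail is step 5, the new asymmetric cyclisation. Possible failures are low ee and protonation at the other alkene carbon, which leads via an o-quinone methide to loss of eugenol and a 3-benzylbenzofuran. The product could also racemise slowly by reversible ring opening if left with the acid. The fallback sets out from 8 and comes back at 10. Compound 8 is cyclised with an achiral acid (10 mol% diphenyl phosphate or CSA, CH2Cl2, rt), a known acid-catalysed hydroalkoxylation of an o-hydroxystilbene under thermodynamic trans control. This gives the racemic trans product, that is 10 together with (2R,3S)-5-allyl-3-[(4-allyl-2-methoxyphenoxy)methyl]-2-(4-hydroxy-3-methoxyphenyl)-7-methoxy-2,3-dihydrobenzofuran F1. The enantiomers are separated by preparative chiral SFC on a polysaccharide carbamate phase to give 10 (maximum 50%).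

Second is step 4, the Suzuki coupling that makes 8. The internal boronate is hindered and can protodeboronate. Pd(0) or the alkenyl-Pd intermediate could ionise or β-eliminate the allylic aryl ether, and warm base could start a racemic background cyclisation of 8. The fallback sets out from 6 (with 7) and comes back at 8 without palladium. The C–B bond of 6 is oxidised (NaBO3·4H2O, THF/H2O, rt) to 1-(4-allyl-2-methoxyphenoxy)-3-(4-hydroxy-3-methoxyphenyl)propan-2-one F2. Compound 7 is converted into its O,C-dianion (n-BuLi, 2.1 equiv per 7, THF, −78 °C) and transmetalated with CeCl3 to suppress enolisation. Three equivalents of this reagent are added to F2 to give racemic 4-allyl-2-[1-(4-allyl-2-methoxyphenoxy)-2-hydroxy-3-(4-hydroxy-3-methoxyphenyl)propan-2-yl]-6-methoxyphenol F3. Dehydration of this tertiary benzylic alcohol (cat. PPTS, toluene, 50 °C, via the o-quinone methide) gives 8 as an E/Z mixture, which is acceptable because step 5 erases the alkene geometry.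

Third is step 3, the chemoselective ring bromination of eugenol. NBS may also attack the allyl C=C or over-brominate. The fallback sets out from 1 and comes back at 7 by the classical over-bromination/debromination sequence. Eugenol is treated with Br2 (2.05 equiv, CH2Cl2, 0 °C), which brominates the ring ortho to OH and adds across the alkene to give 2-bromo-4-(2,3-dibromopropyl)-6-methoxyphenol F4. Zinc dust (AcOH/EtOH, rt) then removes the vicinal dibromide reductively and regenerates the allyl group, giving 7.

## Further compounds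

F1 | step 5 | (2R,3S)-5-allyl-3-[(4-allyl-2-methoxyphenoxy)methyl]-2-(4-hydroxy-3-methoxyphenyl)-7-methoxy-2,3-dihydrobenzofuran (enantiomer of 10) | C=CCc1ccc(OC[C@@H]2c3cc(CC=C)cc(OC)c3O[C@H]2c2ccc(O)c(OC)c2)c(OC)c1
F2 | step 4 | 1-(4-allyl-2-methoxyphenoxy)-3-(4-hydroxy-3-methoxyphenyl)propan-2-one | C=CCc1ccc(OCC(=O)Cc2ccc(O)c(OC)c2)c(OC)c1
F3 | step 4 | 4-allyl-2-[1-(4-allyl-2-methoxyphenoxy)-2-hydroxy-3-(4-hydroxy-3-methoxyphenyl)propan-2-yl]-6-methoxyphenol (racemic) | C=CCc1ccc(OCC(O)(Cc2ccc(O)c(OC)c2)c2cc(CC=C)cc(OC)c2O)c(OC)c1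
F4 | step 3 | 2-bromo-4-(2,3-dibromopropyl)-6-methoxyphenol (racemic) | BrCC(Br)Cc1cc(Br)c(O)c(OC)c1
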